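The runs come from a simulation with made-up constants.

I have no rate law to integrate for the spring flask, and its charge of 0.300 M is twice that of the summer run.

| setting | dusk | noon | dawn | summer | spring |
|---|---|---|---|---|---|
| starting material | 0.100 M | 0.0400 M | 0.100 M | 0.150 M | 0.300 M |
| target |  |  | 0.0500 M |  |  |
| time |  |  |  |  | 5.5 h |

| run | time / h | [target] / M |
|---|---|---|
| dusk run | 0.22 | 0.0013 |
| dusk run | 0.35 | 0.0033 |
| dusk run | 0.55 | 0.0059 |
| dusk run | 0.87 | 0.0113 |
| dusk run | 1.4 | 0.0197 |
| dusk run | 2.2 | 0.0312 |
| dusk run | 3.5 | 0.0430 |
| dusk run | 5.5 | 0.0505 |
| noon run | 0.22 | 5 × 10⁻⁴ |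
| noon run | 0.35 | 0.0011 |
| noon run | 0.55 | 0.0012 |
| noon run | 0.87 | 0.0028 |
| noon run | 1.4 | 0.0048 |
| noon run | 2.2 | 0.0090 |
| noon run | 3.5 | 0.0134 |
| noon run | 5.5 | 0.0161 |
| dawn run | 0.22 | 0.0505 |
| dawn run | 0.35 | 0.0519 |
| dawn run | 0.55 | 0.0534 |
| dawn run | 0.87 | 0.0576 |
| dawn run | 1.4 | 0.0639 |
| dawn run | 2.2 | 0.0722 |
| dawn run | 3.5 | 0.0790 |
| dawn run | 5.5 | 0.0809 |
| summer run | 0.22 | 0.0037 |
| summer run | 0.35 | 0.0059 |
| summer run | 0.55 | 0.0112 |
| summer run | 0.87 | 0.0202 |
| summer run | 1.4 | 0.0349 |
| summer run | 2.2 | 0.0527 |
| summer run | 3.5 | 0.0706 |
| summer run | 5.5 | 0.0802 |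

(readings scatter by 3 × 10⁻⁴ M)

- order of the initial rate in [starting material], near the charge of the dusk run, the rate being that where two percent of its starting material are target (one fixed amount of target, the same in the runs compared)
- target in the spring run at 5.5 h, as a share of the starting material charged

- Overall: starting material -> target.
- Constant volume, constant temperature.
- An order is taken over about fifteen percent of the charge, up and down.

I compare the runs at 5.5 h, the time asked, which lies where the readings of the dusk run have begun to flatten after a lag (induction period). I reckon the target there as a share of the starting material charged: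

- noon run: 40.2%
- dusk run: 50.5%
- summer run: 53.5%

Reading down these lines, the share rises with the charge, but the charges are not evenly spaced. I therefore reckon the percentage points of share gained at 5.5 h for each doubling of the charge. Between the noon and dusk runs that gain is 7.8 percentage points. Between the dusk and summer runs it is 5.1 points, smaller than the gain below it, and I carry this latest figure as the doubling step.

The spring flask lies one doubling above the summer run. Adding the latest step gives me 58.5%, and I lean below that figure, since the step has been shrinking.

The forecast gives an order of 1.1 (0.8 to 1.4) and a share of 57% (53% to 62%): “Extrapolating to 0.300 M gives about 57%.” That share is lower than mine and implies a doubling step of 3.5 points.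

The simulation gives an order of 1.1 and a share of 57.7%. The doubling step from the summer run to the spring flask is therefore 4.2 points, smaller than the 5.1 points I carried and larger than the forecast's 3.5 points.

    2 starting material ⇌ intermediate + starting material (5.652 M⁻¹ h⁻¹, 5.976 M⁻¹ h⁻¹)
    intermediate → target (0.7380 h⁻¹)
    starting material → target (0.04356 h⁻¹)
    target → decomposed product (0.09000 h⁻¹)

In the spring flask the starting material feeds the intermediate with a forward half-life of 0.295 h at the charge, by that step alone, while the intermediate turns to target with a longer mean life of 1.36 h. Through the 5.5 h, the direct step takes starting material to target with a mean life of 23.0 h by that step alone, the target goes to decomposed product with a mean life of 11.1 h, and the target ends at 57.7% of the starting material charged.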